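Everything rests on reading the cyclohexenone ring (C1–C6) with its exocyclic carbon C7 as benzoic acid. The feature exploited is the cis pair of C–O bonds on neighbouring ring carbons, the tertiary C4 hydroxyl and the C5 end of the C5–C6 epoxide, with C7 on C4 as a carboxyl sits on an ipso carbon. A benzoate 1,2-dioxygenase adds O2 across the ipso and ortho carbons of unprotected benzoic acid and so forms both C–O bonds, both stereocentres and a diene in one operation. Later, C5–O displaces a trans bromide at C6, the diene supplies C1=O and C2=C3, and the chains arrive by Cu-catalysed amidation (C2–N) and Stille coupling (C8–C9).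

Key step: step 1

Remark 1: target numbering is used for all ring compounds (C1 ketone, C2 N-bearing, C3 vinylic CH, C4 carbinol, C5/C6 epoxide, C7 first chain carbon). α is the ring face that carries the C4 oxygen and β is the opposite face.
Remark 2: the target is (4S,5R,6S) with C4–OH and the epoxide oxygen both α. The (1S,2R)-diol 2 maps onto it directly. The C4 descriptor reads R in the alkynyl and stannylvinyl intermediates only because CIP priorities change.
Remark 3 (assumption): a benzoate-dioxygenase strain blocked in the diol dehydrogenase is taken as an obtainable biocatalyst, from a culture collection or as recombinant cells expressing benABC.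

**Part A – ring core**

Step 1
Reactants: 1 benzoic acid (fed as sodium benzoate)
Product: 2 (1S,2R)-1,2-dihydroxycyclohexa-3,5-diene-1-carboxylic acid
Conditions: Ralstonia eutropha B9 whole cells (benzoate 1,2-dioxygenase active, diol dehydrogenase blocked), benzoate fed-batch, D-fructose, mineral salts medium, pH 7.4, air, 30 °C; cell-free broth concentrated, pH 3 at 0 °C, EtOAc
Reagents that add atoms: dioxygen, O=O
Why: The Rieske non-haem iron dioxygenase binds benzoate through its carboxylate, activates O2 at the mononuclear iron with two electrons from NADH and transfers both oxygen atoms suprafacially to the ipso–ortho π bond, forming the C4–O and C5–O bonds; this is a known enzymatic dearomatising cis-dihydroxylation. The strain lacks the diol dehydrogenase, so the diol should accumulate instead of being rearomatised to catechol with loss of CO2. No ring is closed; the arene carbocycle is kept and becomes the cyclohexenone ring. Both stereocentres (acid C1 = C4, S; acid C2 = C5, R) are controlled by the active site: the cis relation comes from delivery of both oxygens from one iron-bound O2 unit, and the absolute sense comes from the single binding orientation of benzoate. The selectivity needed is ipso,ortho rather than ortho,meta attack; the carboxylate anchor secures it, and the two ortho positions of benzoate are equivalent, so no regioisomer can arise.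

Step 2
Reactants: 2 (1S,2R)-1,2-dihydroxycyclohexa-3,5-diene-1-carboxylic acid
Product: 3 methyl (1S,2R)-1,2-dihydroxycyclohexa-3,5-diene-1-carboxylate
Conditions: MeI, K2CO3, DMF, 0 °C → rt
Reagents that add atoms: iodomethane, CI
Why: SN2 O-alkylation of the carboxylate under non-acidic conditions avoids acid-promoted dehydrative rearomatisation and leaves both hydroxyls and both stereocentres untouched.

Step 3
Reactants: 3 methyl (1S,2R)-1,2-dihydroxycyclohexa-3,5-diene-1-carboxylate
Product: 4 methyl (3aS,7aR)-2,2-dimethyl-3a,7a-dihydro-1,3-benzodioxole-3a-carboxylate (C4,C5-O-isopropylidene ester)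
Conditions: Me2C(OMe)2, p-TsOH·H2O (cat.), acetone, rt
Reagents that add atoms: 2,2-dimethoxypropane, COC(C)(C)OC
Why: Acid-catalysed transketalisation closes a cis-fused dioxolane on the cis-1,2-diol, which protects both hydroxyls in one step and shields the α face for step 6.

Step 4
Reactants: 4 methyl (3aS,7aR)-2,2-dimethyl-3a,7a-dihydro-1,3-benzodioxole-3a-carboxylate
Product: 6 (3aR,7aR)-3a-ethynyl-2,2-dimethyl-3a,7a-dihydro-1,3-benzodioxole, via (3aS,7aR)-2,2-dimethyl-3a,7a-dihydro-1,3-benzodioxole-3a-carbaldehyde 5 (not isolated)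
Conditions: DIBAL-H, CH2Cl2, −78 °C; MeOH, then K2CO3, MeC(O)C(N2)P(O)(OMe)2, −78 °C → rt; Rochelle salt work-up
Reagents that add atoms: dimethyl (1-diazo-2-oxopropyl)phosphonate, CC(=O)C(=[N+]=[N-])P(=O)(OC)OC
Why: Partial DIBAL-H reduction of an α-alkoxy ester (chelated aluminium hemiacetal, stable at −78 °C) followed in the same flask by Ohira–Bestmann (Seyferth–Gilbert) homologation is a known one-pot ester-to-alkyne sequence, and aldehyde 5 has no α-hydrogen, so C4 cannot epimerise.

Step 5
Reactants: 6 (3aR,7aR)-3a-ethynyl-2,2-dimethyl-3a,7a-dihydro-1,3-benzodioxole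
Product: 8 triethyl{[(3aR,7aR)-2,2-dimethyl-3a,7a-dihydro-1,3-benzodioxol-3a-yl]ethynyl}silane, via the lithium acetylide of 6, compound 7 (not isolated)
Conditions: n-BuLi, THF, −78 °C; Et3SiCl, −78 °C → rt
Reagents that add atoms: chlorotriethylsilane, CC[Si](Cl)(CC)CC; n-butyllithium, [Li]CCCC (lithium in 7 only)
Why: Deprotonation of the most acidic C–H and C-silylation of the acetylide give a cap that blocks iodoalkyne and copper acetylide formation in steps 9 and 18 and tolerates aqueous acid and carbonate bases.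

Step 6
Reactants: 8 triethyl{[(3aR,7aR)-2,2-dimethyl-3a,7a-dihydro-1,3-benzodioxol-3a-yl]ethynyl}silane
Product: 9 (3aR,6R,7S,7aS)-7-bromo-2,2-dimethyl-3a-[(triethylsilyl)ethynyl]-3a,6,7,7a-tetrahydro-1,3-benzodioxol-6-ol (C6–Br β, C1–OH α)
Conditions: NBS, THF–H2O (4:1), 0 °C, dark
Reagents that add atoms: N-bromosuccinimide, O=C1CCC(=O)N1Br; water, O
Why: In this bromohydrin formation Br+ should reach the less hindered C6=C1 alkene from the β face opposite the acetonide and water should open the bromonium ion at the allylic C1 from the α face, which places C6–Br trans to C5–O (the C1 centre is erased in step 7).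

Step 7
Reactants: 9 bromohydrin (C6–Br β, C1–OH α)
Product: 10 (3aR,7R,7aS)-7-bromo-2,2-dimethyl-3a-[(triethylsilyl)ethynyl]-7,7a-dihydro-1,3-benzodioxol-6(3aH)-one (6-bromo enone)
Conditions: Dess–Martin periodinane, CH2Cl2, 0 °C → rt
Reagents that add atoms: none
Why: Dess–Martin oxidation of the secondary allylic alcohol under near-neutral conditions installs the C1 ketone, removes the only hydroxyl that could compete for the bromide, and activates C6–Br for displacement.

Step 8
Reactants: 10 6-bromo enone acetonide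
Product: 12 (4R,5R,6S)-5,6-epoxy-4-hydroxy-4-[(triethylsilyl)ethynyl]cyclohex-2-en-1-one (epoxide O and C4–OH both α), via (4R,5S,6R)-6-bromo-4,5-dihydroxy-4-[(triethylsilyl)ethynyl]cyclohex-2-en-1-one 11 (not isolated)
Conditions: TFA–H2O (9:1), CH2Cl2, 0 °C → rt; evaporate with toluene; K2CO3, MeCN, 0 °C
Reagents that add atoms: none
Why: Acetal hydrolysis followed by irreversible halohydrin-to-epoxide closure (the ring-closing half of a Darzens reaction) lets the enzymatically installed C5–O attack C6 from the α face with inversion, so C6 is set cis to C4–OH, and any C6-epimerised bromide cannot close and re-equilibrates through the enol.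

Step 9
Reactants: 12 (4R,5R,6S)-5,6-epoxy-4-hydroxy-4-[(triethylsilyl)ethynyl]cyclohex-2-en-1-one
Product: 13 (4R,5R,6S)-5,6-epoxy-4-hydroxy-2-iodo-4-[(triethylsilyl)ethynyl]cyclohex-2-en-1-one
Conditions: I2, pyridine–CH2Cl2 (1:1), 0 °C → rt, dark
Reagents that add atoms: iodine, II
Why: Baylis–Hillman-type α-iodination of an enone (pyridine adds at C3, the enolate captures iodine at C2, pyridine is expelled) is known for 4,4-disubstituted and 5,6-epoxy cyclohexenones, and it is run before any tin is present so no iododestannylation can occur.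

**Part B – upper chain**

Step 10
Reactants: 14 (E)-4-methylpent-2-enal; 15 triethyl (E)-4-phosphonocrotonate
Product: 17 ethyl (2E,4E,6E)-8-methylnona-2,4,6-trienoate, via the lithiated phosphonate 16 (not isolated)
Conditions: LiHMDS, THF, −78 °C; then 14, −78 → 0 °C
Reagents that add atoms: lithium hexamethyldisilazide, [Li]N([Si](C)(C)C)[Si](C)(C)C (lithium in 16 only)
Why: The vinylogous Horner–Wadsworth–Emmons olefination with a stabilised allylic phosphonate anion reacts at its α-carbon and should give the new C4=C5 alkene E under thermodynamic control, while both existing E alkenes are retained.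

Step 11
Reactants: 17 ethyl (2E,4E,6E)-8-methylnona-2,4,6-trienoate
Product: 18 (2E,4E,6E)-8-methylnona-2,4,6-trienoic acid
Conditions: LiOH, THF–MeOH–H2O, rt; then 1 M HCl
Reagents that add atoms: lithium hydroxide, [Li+].[OH-]
Why: Simple saponification, in which the conjugated all-E triene is the thermodynamic geometry and is not disturbed.

Step 12
Reactants: 18 (2E,4E,6E)-8-methylnona-2,4,6-trienoic acid
Product: 20 (2E,4E,6E)-8-methylnona-2,4,6-trienamide, via (2E,4E,6E)-8-methylnona-2,4,6-trienoyl chloride 19 (not isolated)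
Conditions: (COCl)2, DMF (cat.), CH2Cl2, 0 °C; evaporate; NH3 (0.5 M in dioxane), 0 °C
Reagents that add atoms: ammonia, N; oxalyl chloride, O=C(Cl)C(=O)Cl (chlorine in 19 only)
Why: Vilsmeier-catalysed acid chloride formation and aminolysis take place at the acyl carbon far faster than any conjugate addition to the polyene.

**Part C – lower chain**

Step 13
Reactants: 21 cyclopentane-1,3-dione
Product: 22 3-hydroxy-2-nitrocyclopent-2-en-1-one (2-nitrocyclopentane-1,3-dione)
Conditions: fuming HNO3, CH2Cl2, 0 °C
Reagents that add atoms: nitric acid, O[N+](=O)[O-]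
Why: Electrophilic nitration of the enol of a cyclic 1,3-diketone occurs at C2, its only nucleophilic carbon, as known for dimedone-type diones.

Step 14
Reactants: 22 3-hydroxy-2-nitrocyclopent-2-en-1-one
Product: 23 2-amino-3-hydroxycyclopent-2-en-1-one hydrochloride
Conditions: H2 (1 atm), 10 % Pd/C, EtOH, HCl, rt
Reagents that add atoms: hydrogen chloride, Cl
Why: Catalytic hydrogenation reduces the nitro group, and trapping as the hydrochloride prevents self-condensation and air oxidation of the 2-amino-1,3-dione.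

Step 15
Reactants: 24 ethyl (E)-4-oxobut-2-enoate
Product: 25 ethyl (2E,4E)-5-iodopenta-2,4-dienoate
Conditions: CrCl2, CHI3, THF, 0 °C
Reagents that add atoms: iodoform, IC(I)I
Why: In the Takai olefination the gem-dichromium species adds only to the aldehyde and eliminates to the E-vinyl iodide, the E-enoate stays untouched, and any minor 4Z isomer can be removed at the crystalline acid stage.

Step 16
Reactants: 25 ethyl (2E,4E)-5-iodopenta-2,4-dienoate
Product: 26 (2E,4E)-5-iodopenta-2,4-dienoic acid
Conditions: LiOH, THF–H2O, 0 °C → rt; then 1 M HCl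
Reagents that add atoms: lithium hydroxide, [Li+].[OH-]
Why: Saponification at low temperature is faster than addition–elimination at the iodine-bearing terminus.

Step 17
Reactants: 26 (2E,4E)-5-iodopenta-2,4-dienoic acid; 23 2-amino-3-hydroxycyclopent-2-en-1-one hydrochloride
Product: 28 (2E,4E)-N-(2-hydroxy-5-oxocyclopent-1-en-1-yl)-5-iodopenta-2,4-dienamide, via (2E,4E)-5-iodopenta-2,4-dienoyl chloride 27 (not isolated)
Conditions: (COCl)2, DMF (cat.), CH2Cl2, 0 °C; evaporate; 23, Et3N, CH2Cl2–DMF, 0 °C → rt
Reagents that add atoms: oxalyl chloride, O=C(Cl)C(=O)Cl (chlorine in 27 only)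
Why: Schotten–Baumann-type N-acylation of the liberated amine gives the amide, and any enol ester formed at oxygen should pass its acyl group to the adjacent nitrogen (O→N acyl shift) to give the more stable amide.

**Part D – assembly**

Step 18
Reactants: 13 (4R,5R,6S)-5,6-epoxy-4-hydroxy-2-iodo-4-[(triethylsilyl)ethynyl]cyclohex-2-en-1-one; 20 (2E,4E,6E)-8-methylnona-2,4,6-trienamide
Product: 29 (2E,4E,6E)-N-{(4R,5R,6S)-5,6-epoxy-4-hydroxy-1-oxo-4-[(triethylsilyl)ethynyl]cyclohex-2-en-2-yl}-8-methylnona-2,4,6-trienamide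
Conditions: CuI (10 mol %), MeNHCH2CH2NHMe (20 mol %), Cs2CO3, THF, 50 °C, Ar
Reagents that add atoms: none
Why: Goldberg–Buchwald Cu(I)/diamine amidation of a vinyl iodide with a primary amide should be favoured by the carbonyl-activated C2–I bond, while the substrate has no enolisable proton apart from the epoxide C6–H, the cis hydroxy epoxide cannot undergo epoxide migration, and neither tin nor a free alkyne is present to intercept copper.

Step 19
Reactants: 29 silyl-capped amide
Product: 30 (2E,4E,6E)-N-[(4R,5R,6S)-5,6-epoxy-4-ethynyl-4-hydroxy-1-oxocyclohex-2-en-2-yl]-8-methylnona-2,4,6-trienamide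
Conditions: TBAF–AcOH (1:1), THF, 0 °C
Reagents that add atoms: none
Why: Fluoride-induced protiodesilylation of the alkynylsilane is buffered with acetic acid so that the epoxy enone never meets a basic medium.

Step 20
Reactants: 30 terminal alkyne
Product: 31 (2E,4E,6E)-N-{(4R,5R,6S)-5,6-epoxy-4-hydroxy-1-oxo-4-[(E)-2-(tributylstannyl)ethenyl]cyclohex-2-en-2-yl}-8-methylnona-2,4,6-trienamide
Conditions: Bu3SnH (slow addition), PdCl2(PPh3)2 (3 mol %), THF, 0 °C
Reagents that add atoms: tributyltin hydride, CCCC[SnH](CCCC)CCCC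
Why: Pd-catalysed syn-hydrostannylation of a terminal alkyne sets the E C7=C8 geometry, the bulk of the tertiary propargylic carbinol should steer tin to the distal C8, and alkynes react much faster than enones in the absence of an acid co-catalyst.

Step 21
Reactants: 31 vinylstannane; 28 (2E,4E)-N-(2-hydroxy-5-oxocyclopent-1-en-1-yl)-5-iodopenta-2,4-dienamide
Product: 32 manumycin G, (4S,5R,6S)
Conditions: PdCl2(MeCN)2 (5 mol %), DMF, rt, dark, Ar
Reagents that add atoms: none
Why: The Stille coupling forms C8–C9 with retention of both alkene geometries under neutral conditions at room temperature, which are known to tolerate a free tertiary hydroxyl, an epoxy ketone and the acidic enol amide in 4-hydroxy-4-(stannylvinyl)epoxycyclohexenones.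

**Compound list**

1 | benzoic acid | OC(=O)c1ccccc1 | starting material
2 | (1S,2R)-1,2-dihydroxycyclohexa-3,5-diene-1-carboxylic acid | C1=C[C@@](O)(C(=O)O)[C@H](O)C=C1 | intermediate
3 | methyl (1S,2R)-1,2-dihydroxycyclohexa-3,5-diene-1-carboxylate | C1=C[C@@](O)(C(=O)OC)[C@H](O)C=C1 | intermediate
4 | methyl (3aS,7aR)-2,2-dimethyl-3a,7a-dihydro-1,3-benzodioxole-3a-carboxylate | C1=C[C@@](O2)(C(=O)OC)[C@H](OC2(C)C)C=C1 | intermediate
5 | (3aS,7aR)-2,2-dimethyl-3a,7a-dihydro-1,3-benzodioxole-3a-carbaldehyde | C1=C[C@@](O2)(C=O)[C@H](OC2(C)C)C=C1 | intermediate (not isolated)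
6 | (3aR,7aR)-3a-ethynyl-2,2-dimethyl-3a,7a-dihydro-1,3-benzodioxole | C1=C[C@@](O2)(C#C)[C@H](OC2(C)C)C=C1 | intermediate
7 | lithium acetylide of 6 | C1=C[C@@](O2)(C#C[Li])[C@H](OC2(C)C)C=C1 | intermediate (not isolated)
8 | triethyl{[(3aR,7aR)-2,2-dimethyl-3a,7a-dihydro-1,3-benzodioxol-3a-yl]ethynyl}silane | C1=C[C@@](O2)(C#C[Si](CC)(CC)CC)[C@H](OC2(C)C)C=C1 | intermediate
9 | (3aR,6R,7S,7aS)-7-bromo-2,2-dimethyl-3a-[(triethylsilyl)ethynyl]-3a,6,7,7a-tetrahydro-1,3-benzodioxol-6-ol | C1=C[C@@](O2)(C#C[Si](CC)(CC)CC)[C@H](OC2(C)C)[C@@H](Br)[C@@H]1O | intermediate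
10 | (3aR,7R,7aS)-7-bromo-2,2-dimethyl-3a-[(triethylsilyl)ethynyl]-7,7a-dihydro-1,3-benzodioxol-6(3aH)-one | C1=C[C@@](O2)(C#C[Si](CC)(CC)CC)[C@H](OC2(C)C)[C@@H](Br)C1=O | intermediate
11 | (4R,5S,6R)-6-bromo-4,5-dihydroxy-4-[(triethylsilyl)ethynyl]cyclohex-2-en-1-one | C1=C[C@@](O)(C#C[Si](CC)(CC)CC)[C@H](O)[C@@H](Br)C1=O | intermediate (not isolated)
12 | (4R,5R,6S)-5,6-epoxy-4-hydroxy-4-[(triethylsilyl)ethynyl]cyclohex-2-en-1-one | C1=C[C@@](O)(C#C[Si](CC)(CC)CC)[C@@H]2O[C@@H]2C1=O | intermediate
13 | (4R,5R,6S)-5,6-epoxy-4-hydroxy-2-iodo-4-[(triethylsilyl)ethynyl]cyclohex-2-en-1-one | IC1=C[C@@](O)(C#C[Si](CC)(CC)CC)[C@@H]2O[C@@H]2C1=O | intermediate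
14 | (E)-4-methylpent-2-enal | CC(C)/C=C/C=O | starting material
15 | triethyl (E)-4-phosphonocrotonate | CCOC(=O)/C=C/CP(=O)(OCC)OCC | starting material
16 | lithiated triethyl 4-phosphonocrotonate | [Li+].CCOC(=O)/C=C/[CH-]P(=O)(OCC)OCC | intermediate (not isolated)
17 | ethyl (2E,4E,6E)-8-methylnona-2,4,6-trienoate | CC(C)/C=C/C=C/C=C/C(=O)OCC | intermediate
18 | (2E,4E,6E)-8-methylnona-2,4,6-trienoic acid | CC(C)/C=C/C=C/C=C/C(=O)O | intermediate
19 | (2E,4E,6E)-8-methylnona-2,4,6-trienoyl chloride | CC(C)/C=C/C=C/C=C/C(=O)Cl | intermediate (not isolated)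
20 | (2E,4E,6E)-8-methylnona-2,4,6-trienamide | CC(C)/C=C/C=C/C=C/C(N)=O | intermediate
21 | cyclopentane-1,3-dione | O=C1CCC(=O)C1 | starting material
22 | 3-hydroxy-2-nitrocyclopent-2-en-1-one | O=C1CCC(O)=C1[N+](=O)[O-] | intermediate
23 | 2-amino-3-hydroxycyclopent-2-en-1-one hydrochloride | NC1=C(O)CCC1=O.Cl | intermediate
24 | ethyl (E)-4-oxobut-2-enoate | CCOC(=O)/C=C/C=O | starting material
25 | ethyl (2E,4E)-5-iodopenta-2,4-dienoate | CCOC(=O)/C=C/C=C/I | intermediate
26 | (2E,4E)-5-iodopenta-2,4-dienoic acid | OC(=O)/C=C/C=C/I | intermediate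
27 | (2E,4E)-5-iodopenta-2,4-dienoyl chloride | ClC(=O)/C=C/C=C/I | intermediate (not isolated)
28 | (2E,4E)-N-(2-hydroxy-5-oxocyclopent-1-en-1-yl)-5-iodopenta-2,4-dienamide | I/C=C/C=C/C(=O)NC1=C(O)CCC1=O | intermediate
29 | (2E,4E,6E)-N-{(4R,5R,6S)-5,6-epoxy-4-hydroxy-1-oxo-4-[(triethylsilyl)ethynyl]cyclohex-2-en-2-yl}-8-methylnona-2,4,6-trienamide | CC(C)/C=C/C=C/C=C/C(=O)NC1=C[C@@](O)(C#C[Si](CC)(CC)CC)[C@@H]2O[C@@H]2C1=O | intermediate
30 | (2E,4E,6E)-N-[(4R,5R,6S)-5,6-epoxy-4-ethynyl-4-hydroxy-1-oxocyclohex-2-en-2-yl]-8-methylnona-2,4,6-trienamide | CC(C)/C=C/C=C/C=C/C(=O)NC1=C[C@@](O)(C#C)[C@@H]2O[C@@H]2C1=O | intermediate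
31 | (2E,4E,6E)-N-{(4R,5R,6S)-5,6-epoxy-4-hydroxy-1-oxo-4-[(E)-2-(tributylstannyl)ethenyl]cyclohex-2-en-2-yl}-8-methylnona-2,4,6-trienamide | CC(C)/C=C/C=C/C=C/C(=O)NC1=C[C@@](O)(/C=C/[Sn](CCCC)(CCCC)CCCC)[C@@H]2O[C@@H]2C1=O | intermediate
32 | manumycin G, (4S,5R,6S) | CC(C)/C=C/C=C/C=C/C(=O)NC1=C[C@@](O)(/C=C/C=C/C=C/C(=O)NC2=C(O)CCC2=O)[C@@H]2O[C@@H]2C1=O | target

**Step count**

Total step count: 21. Longest linear sequence: 13 steps (steps 1–9 and 18–21).

**Steps most likely to fail**

1. Step 18.
   - What may go wrong: C–N bond formation may be slower than degradation of the iodo epoxy enone under copper and carbonate. Possible degradation paths are hydrodeiodination, conjugate addition of the diamine ligand, and loss of the silyl cap followed by acetylide chemistry.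
   - Fallback, from 13 back to 29: nitrogen is introduced with an ammonia surrogate and acylated afterwards.
   - Buchwald–Hartwig coupling of 13 with benzophenone imine (Pd2(dba)3, Xantphos, Cs2CO3, toluene) should give (4R,5R,6S)-2-[(diphenylmethylidene)amino]-5,6-epoxy-4-hydroxy-4-[(triethylsilyl)ethynyl]cyclohex-2-en-1-one F1.
   - Mild hydrolysis (aqueous citric acid, THF) should give (4R,5R,6S)-2-amino-5,6-epoxy-4-hydroxy-4-[(triethylsilyl)ethynyl]cyclohex-2-en-1-one F2.
   - N-acylation of F2 with acid chloride 19 (pyridine, CH2Cl2, 0 °C; the hindered tertiary hydroxyl stays free) rejoins the route at 29.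

2. Step 20.
   - What may go wrong: palladium hydride or tin hydride may reduce the enone or reductively open the epoxy ketone in competition with alkyne hydrometallation, and proximal stannylation may erode regioselectivity.
   - Fallback, from 30 back to 31: the ketone is masked by a redox detour.
   - Luche reduction of 30 (NaBH4, CeCl3·7H2O, MeOH, −78 °C) should give the C1 carbinol of 30 (either C1 epimer, inconsequential) F3.
   - Hydrostannylation under the same catalysis, now without a reducible carbonyl, should give the C1 carbinol of 31 F4.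
   - Chemoselective allylic oxidation (MnO2, CH2Cl2), which vinylstannanes tolerate, rejoins the route at 31.

3. Step 6.
   - What may go wrong: control in the bromonium opening may be poor, through attack of bromine on the C2=C3 alkene, 1,4-addition of water at C3, or insufficient facial bias. Elimination instead of ring closure may also occur downstream.
   - Fallback, from 8 back to 12: the C6 leaving group is built from a dihydroxylation.
   - OsO4 (cat.)/NMO in acetone–water should attack C6=C1 from the β face to give the C6β,C1β-cis-diol of 8 F5.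
   - MnO2 should oxidise only the allylic C1 hydroxyl to give the 6β-hydroxy enone acetonide F6.
   - MsCl/Et3N at −20 °C should give the 6β-mesyloxy enone acetonide F7.
   - TFA–H2O should release (C4α,C5α)-dihydroxy-6β-mesyloxy enone F8.
   - K2CO3 in MeCN closes the α-epoxide by the same intramolecular SN2 and rejoins the route at 12.

**Further compounds**

F1 | step 18 | (4R,5R,6S)-2-[(diphenylmethylidene)amino]-5,6-epoxy-4-hydroxy-4-[(triethylsilyl)ethynyl]cyclohex-2-en-1-one | C(=NC1=C[C@@](O)(C#C[Si](CC)(CC)CC)[C@@H]2O[C@@H]2C1=O)(c1ccccc1)c1ccccc1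
F2 | step 18 | (4R,5R,6S)-2-amino-5,6-epoxy-4-hydroxy-4-[(triethylsilyl)ethynyl]cyclohex-2-en-1-one | NC1=C[C@@](O)(C#C[Si](CC)(CC)CC)[C@@H]2O[C@@H]2C1=O
F3 | step 20 | C1 carbinol of 30 (C1 configuration open) | CC(C)/C=C/C=C/C=C/C(=O)NC1=C[C@@](O)(C#C)[C@@H]2O[C@@H]2C1O
F4 | step 20 | C1 carbinol of 31 (C1 configuration open) | CC(C)/C=C/C=C/C=C/C(=O)NC1=C[C@@](O)(/C=C/[Sn](CCCC)(CCCC)CCCC)[C@@H]2O[C@@H]2C1O
F5 | step 6 | C6β,C1β-cis-diol of 8 | C1=C[C@@](O2)(C#C[Si](CC)(CC)CC)[C@H](OC2(C)C)[C@@H](O)[C@H]1O
F6 | step 6 | 6β-hydroxy enone acetonide | C1=C[C@@](O2)(C#C[Si](CC)(CC)CC)[C@H](OC2(C)C)[C@@H](O)C1=O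
F7 | step 6 | 6β-mesyloxy enone acetonide | C1=C[C@@](O2)(C#C[Si](CC)(CC)CC)[C@H](OC2(C)C)[C@@H](OS(C)(=O)=O)C1=O
F8 | step 6 | (C4α,C5α)-dihydroxy-6β-mesyloxy enone | C1=C[C@@](O)(C#C[Si](CC)(CC)CC)[C@H](O)[C@@H](OS(C)(=O)=O)C1=O
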